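Everything rests on opening pyran ring F at O1'–C2' and C3'–C4'. These bonds lie on either side of the C2'–C3' edge. Ring D bearing a free phenol (future O1') beside a formyl group (future C4'), plus a 3,4-dibenzyloxycinnamaldehyde, therefore contain all six ring F atoms. This 1,2-relationship on ring D is the feature exploited. A chiral secondary amine joins both partners in one operation (oxa-Michael addition, then aldol condensation), closing ring F and fixing C2'. The surplus formyl carbon on C3' is later excised to a ketone, and C3' follows by relay. The precursor is perbenzylated epiafzelechin 3-O-gallate carrying at C4β a 2,6-dibenzyloxy-3-formyl-4-hydroxyphenyl ring.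

Key step: step 9

**Remarks**
- Numbering is flavan numbering. The upper unit is unprimed (rings A, C, B). The lower unit is primed (aromatic ring D, pyran ring F, catechol ring E). Bn = benzyl.
- The target reads as (−)-epiafzelechin 3-O-gallate-(4β→6)-(−)-epicatechin 3-O-gallate. It is 2R,3R with ring D on the β face of C4 (3,4-trans), and 2'R,3'R (2',3'-cis).
- Assumption: (−)-epiafzelechin is bought as the natural (2R,3R) enantiomer from a natural-product supplier.

**Design points**
- The oxygen that becomes O1' travels through the C4–C6' coupling as a triisopropylsilyl ether, which is bulky enough to screen both carbons ortho to it.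
- The gallate is put on O3 before that coupling, so that it covers the α face of C4.
- The formyl group is delivered by magnesium from the free phenol, so ring A is not attacked.
- The amine must be the (S)-enantiomer, C[Si](C)(C)OC(c1ccccc1)(c1ccccc1)[C@@H]1CCCN1, to obtain 2'R.
- From the salicylaldehyde onward, slow rotation about C4–C6' should give rotamers, which have no stereochemical consequence.

**Route**

Step 1
Reactants: 1 (−)-epiafzelechin
Product: 2 tri-O-benzyl-(−)-epiafzelechin (benzyl ethers on O5, O7 and the para oxygen of ring B; 3-OH free; 2R,3R)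
Conditions: BnBr (3.3 equiv), K2CO3, DMF, 0 °C to rt, argon
Reagents that add atoms: benzyl bromide, BrCc1ccccc1
Why: Williamson ether synthesis: K2CO3 ionises only the three phenols, so the secondary 3-OH stays free, while low temperature and exclusion of air hold back base-induced opening of ring C (loss of C2 integrity) and C-benzylation of ring A, and no stereocenter is touched.

Step 2
Reactants: 2 tri-O-benzyl-(−)-epiafzelechin
Product: 3 4β-(2-ethoxyethoxy) derivative of 2 (2,3-cis, 3,4-trans; 3-OH free)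
Conditions: DDQ (1.5 equiv), EtOCH2CH2OH, CH2Cl2, rt
Reagents that add atoms: 2-ethoxyethanol, CCOCCO
Why: Oxidative benzylic alkoxylation with DDQ: hydride is abstracted from C4 because the resulting cation is stabilised by the three oxygens on ring A, and the alcohol should add to the β face, anti to the 3-OH and ring B, which sets C4 with the 3,4-trans relationship known for benzylated 2,3-cis-flavan-3-ols.

Step 3
Reactants: 3 4β-(2-ethoxyethoxy) ether; 4 3,4,5-tris(benzyloxy)benzoic acid
Product: 5 3-O-[3,4,5-tris(benzyloxy)benzoyl] ester of 3 (C4 electrophile)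
Conditions: DCC, DMAP (cat), CH2Cl2, rt
Reagents that add atoms: none
Why: Steglich esterification proceeds under neutral conditions that spare the acid-labile C4 ether, acylates the only free hydroxyl with retention at C3, and installs the acyl group that will shield the α face in step 5.

Step 4
Reactants: 6 3,5-bis(benzyloxy)phenol
Product: 7 [3,5-bis(benzyloxy)phenoxy]triisopropylsilane
Conditions: TIPSCl, imidazole, DMF, rt
Reagents that add atoms: chlorotriisopropylsilane, CC(C)[Si](Cl)(C(C)C)C(C)C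
Why: Standard imidazole-promoted silylation of a phenol; triisopropylsilyl is chosen because it is bulky enough to screen both carbons ortho to its oxygen and survives Me3SiOTf at low temperature.

Step 5
Reactants: 5 C4 electrophile; 7 TIPS ether of 3,5-bis(benzyloxy)phenol
Product: 8 symmetric C4 adduct (benzylated epiafzelechin 3-O-gallate bearing at C4β a 2,6-bis(benzyloxy)-4-(triisopropylsilyloxy)phenyl ring D)
Conditions: 5 added slowly to 7 (4 equiv), Me3SiOTf (20 mol %), 4 Å MS, CH2Cl2, −78 to −40 °C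
Reagents that add atoms: none
Why: Lewis acid promoted Friedel–Crafts alkylation of the type used to make interflavan bonds: ionisation of the C4 ether gives a benzylic cation whose α face is covered by the neighbouring 3-O-acyl group and ring B, so the arene should enter from the β face (C4 set 3,4-trans), the OTIPS group should steer attack to the carbon between the two benzyloxy groups, and slow addition of 5 to excess 7 suppresses self-condensation through ring A.

Step 6
Reactants: 8 symmetric C4 adduct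
Product: 9 ring D phenol (as 8, with a free OH para to C4)
Conditions: Bu4NF, AcOH, THF, 0 °C
Reagents that add atoms: none
Why: Fluoride-induced cleavage of the aryl silyl ether, buffered with AcOH so that the liberated phenoxide cannot attack the gallate ester, leaves benzyl ethers and all stereocenters untouched.

Step 7
Reactants: 9 ring D phenol
Product: 10 ring D salicylaldehyde (benzylated epiafzelechin 3-O-gallate bearing at C4β the 2,6-bis(benzyloxy)-3-formyl-4-hydroxyphenyl ring)
Conditions: MgCl2, Et3N, (CH2O)n, THF, 65 °C; then cold 1 M HCl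
Reagents that add atoms: paraformaldehyde (as formaldehyde), C=O
Why: Casnati–Skattebøl ortho-formylation: magnesium binds the only free phenol and delivers formaldehyde to a carbon ortho to it, so the nucleophilic C6 and C8 of ring A (which a Vilsmeier reagent would attack) are spared, and because the two ortho carbons of ring D are interchanged by rotation about C4–C6' a single aldehyde results, which fixes the 4→6 connectivity.

Step 8
Reactants: 11 3,4-bis(benzyloxy)benzaldehyde
Product: 12 (E)-3-[3,4-bis(benzyloxy)phenyl]acrylaldehyde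
Conditions: Ph3P=CHCHO (1.1 equiv), toluene, 80 °C
Reagents that add atoms: (triphenylphosphoranylidene)acetaldehyde, O=CC=P(c1ccccc1)(c1ccccc1)c1ccccc1
Why: Wittig olefination with a stabilised formyl ylide gives the E-enal, and keeping the ylide close to one equivalent curbs a second homologation.

Step 9
Reactants: 10 ring D salicylaldehyde; 12 (E)-3-[3,4-bis(benzyloxy)phenyl]acrylaldehyde
Product: 15 protected dimer whose lower unit is the (2'R)-2'-aryl-2H-chromene-3'-carbaldehyde joined through C6', via iminium ion 13 (not isolated), via oxa-Michael enamine 14 (not isolated)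
Conditions: (S)-2-[diphenyl(trimethylsilyloxy)methyl]pyrrolidine (30 mol %), 2-nitrobenzoic acid (30 mol %), 12 (2 equiv), 4 Å MS, toluene, rt to 40 °C
Reagents that add atoms: none
Why: The amine condenses with 12 to the E-configured iminium ion 13, the ring D phenol of 10 adds to its β carbon (O1'–C2') to give enamine 14, the α carbon of 14 attacks the neighbouring formyl carbon (C3'–C4'), and loss of water with hydrolysis releases 15 and the amine. This is the known diarylprolinol silyl ether catalysed oxa-Michael/aldol condensation of salicylaldehydes with cinnamaldehydes, applied here to a more hindered and more electron-rich aldehyde. Ring F closes in a 6-(enolexo)-exo-trig mode. C2' is controlled by the catalyst: in 13 the CPh2(OSiMe3) group of the (S)-amine covers the Re face of the β carbon, so the phenol should enter from the Si face, which corresponds to 2'R, and any 2'S epimer would be a diastereomer removable by chromatography. The step needs chemo-, regio- and facial selectivity: 10 has a single free OH, ortho to its single formyl group and para to C6', so only the 4→6 chromene can form, and the stereocenters of the upper unit lie too far from O1' to override the catalyst. The acid co-catalyst speeds iminium formation and dehydration, and the sieves pull the reversible sequence forward.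

Step 10
Reactants: 15 chromene-3'-carbaldehyde dimer
Product: 17 (2'R)-flavan-3'-one dimer, via enol formate 16 (not isolated)
Conditions: 30% aq H2O2 (1.5 equiv), (2-O2NC6H4Se)2 (5 mol %), CH2Cl2, rt; Na2S2O3 wash; then KHCO3 (cat), MeOH–THF, 0 °C
Reagents that add atoms: hydrogen peroxide, OO
Why: Baeyer–Villiger oxidation of an α-substituted β-aryl enal by the areneperseleninic acid cycle: the electron-rich vinyl group should migrate in preference to hydrogen to give enol formate 16, whose very labile formyl group is removed by base-catalysed methanolysis at 0 °C, mild enough to spare the gallate ester and the enolisable C2' center of 17.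

Step 11
Reactants: 17 (2'R)-flavan-3'-one dimer
Product: 18 (2'R,3'R)-flavan-3'-ol dimer (2',3'-cis, free 3'-OH)
Conditions: LiBH(s-Bu)3, LiBr, THF, −78 °C; then AcOH
Reagents that add atoms: none
Why: Diastereoselective ketone reduction with a bulky trialkylborohydride: hydride should reach C3' from the face opposite ring E and so give the cis alcohol (3'R), as established for benzylated flavan-3-ones on the way from catechins to epicatechins, and the ester is inert at −78 °C.

Step 12
Reactants: 18 (2'R,3'R)-flavan-3'-ol dimer; 4 3,4,5-tris(benzyloxy)benzoic acid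
Product: 19 trideca-O-benzyl derivative of the target
Conditions: DCC, DMAP, CH2Cl2, rt
Reagents that add atoms: none
Why: Steglich esterification of the axial 3'-OH with retention, well established for benzylated epicatechins, while the upper ester and all ethers are inert.

Step 13
Reactants: 19 trideca-O-benzyl derivative
Product: 20 (−)-epiafzelechin 3-O-gallate-(4β→6)-(−)-epicatechin 3-O-gallate (target)
Conditions: H2 (1 atm), Pd(OH)2/C, THF–MeOH–H2O, rt
Reagents that add atoms: none
Why: Catalytic hydrogenolysis removes all thirteen benzyl ethers under neutral conditions that are known to leave the interflavan bond, the benzylic C2–O1 bonds and the gallate esters of procyanidin gallates intact, and no stereocenter is affected.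

**Compound list**

1 | (−)-epiafzelechin, (2R,3R) | O[C@@H]1Cc2c(O)cc(O)cc2O[C@@H]1c1ccc(O)cc1 | starting material
2 | tri-O-benzyl-(−)-epiafzelechin | O[C@@H]1Cc2c(OCc7ccccc7)cc(OCc7ccccc7)cc2O[C@@H]1c1ccc(OCc7ccccc7)cc1 | intermediate
3 | 4β-(2-ethoxyethoxy)-tri-O-benzyl-epiafzelechin | O[C@@H]1[C@@H](OCCOCC)c2c(OCc7ccccc7)cc(OCc7ccccc7)cc2O[C@@H]1c1ccc(OCc7ccccc7)cc1 | intermediate
4 | 3,4,5-tris(benzyloxy)benzoic acid | OC(=O)c1cc(OCc2ccccc2)c(OCc2ccccc2)c(OCc2ccccc2)c1 | starting material
5 | 3-O-[tris(benzyloxy)benzoyl] ester of 3 | O=C(O[C@@H]1[C@@H](OCCOCC)c2c(OCc7ccccc7)cc(OCc7ccccc7)cc2O[C@@H]1c1ccc(OCc7ccccc7)cc1)c1cc(OCc7ccccc7)c(OCc7ccccc7)c(OCc7ccccc7)c1 | intermediate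
6 | 3,5-bis(benzyloxy)phenol | Oc1cc(OCc2ccccc2)cc(OCc2ccccc2)c1 | starting material
7 | [3,5-bis(benzyloxy)phenoxy]triisopropylsilane | CC(C)[Si](Oc1cc(OCc2ccccc2)cc(OCc2ccccc2)c1)(C(C)C)C(C)C | intermediate
8 | symmetric C4β adduct with 2,6-bis(benzyloxy)-4-(triisopropylsilyloxy)phenyl ring D | O=C(O[C@@H]1[C@@H](c2c(OCc7ccccc7)cc(O[Si](C(C)C)(C(C)C)C(C)C)cc2OCc7ccccc7)c2c(OCc7ccccc7)cc(OCc7ccccc7)cc2O[C@@H]1c1ccc(OCc7ccccc7)cc1)c1cc(OCc7ccccc7)c(OCc7ccccc7)c(OCc7ccccc7)c1 | intermediate
9 | ring D phenol | O=C(O[C@@H]1[C@@H](c2c(OCc7ccccc7)cc(O)cc2OCc7ccccc7)c2c(OCc7ccccc7)cc(OCc7ccccc7)cc2O[C@@H]1c1ccc(OCc7ccccc7)cc1)c1cc(OCc7ccccc7)c(OCc7ccccc7)c(OCc7ccccc7)c1 | intermediate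
10 | ring D salicylaldehyde (key-step precursor) | O=C(O[C@@H]1[C@@H](c2c(OCc7ccccc7)cc(O)c(C=O)c2OCc7ccccc7)c2c(OCc7ccccc7)cc(OCc7ccccc7)cc2O[C@@H]1c1ccc(OCc7ccccc7)cc1)c1cc(OCc7ccccc7)c(OCc7ccccc7)c(OCc7ccccc7)c1 | intermediate
11 | 3,4-bis(benzyloxy)benzaldehyde | O=Cc1ccc(OCc2ccccc2)c(OCc2ccccc2)c1 | starting material
12 | (E)-3-[3,4-bis(benzyloxy)phenyl]acrylaldehyde | O=C/C=C/c1ccc(OCc2ccccc2)c(OCc2ccccc2)c1 | intermediate
13 | E-iminium ion of 12 with the (S)-amine, 2-nitrobenzoate salt | C[Si](C)(C)OC(c1ccccc1)(c1ccccc1)[C@@H]1CCC/[N+]1=C\C=C\c1ccc(OCc2ccccc2)c(OCc2ccccc2)c1.[O-]C(=O)c1ccccc1[N+](=O)[O-] | intermediate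
14 | oxa-Michael enamine (O1'–C2' formed, C2' configured as in 15) | O=C(O[C@@H]1[C@@H](c2c(OCc7ccccc7)cc(O[C@@H](/C=C/N4CCC[C@H]4C(c5ccccc5)(c5ccccc5)O[Si](C)(C)C)c6ccc(OCc7ccccc7)c(OCc7ccccc7)c6)c(C=O)c2OCc7ccccc7)c2c(OCc7ccccc7)cc(OCc7ccccc7)cc2O[C@@H]1c1ccc(OCc7ccccc7)cc1)c1cc(OCc7ccccc7)c(OCc7ccccc7)c(OCc7ccccc7)c1 | intermediate
15 | (2'R)-2H-chromene-3'-carbaldehyde dimer (key-step product) | O=C(O[C@@H]1[C@@H](c2c(OCc7ccccc7)cc3c(c2OCc7ccccc7)C=C(C=O)[C@@H](c2ccc(OCc7ccccc7)c(OCc7ccccc7)c2)O3)c2c(OCc7ccccc7)cc(OCc7ccccc7)cc2O[C@@H]1c1ccc(OCc7ccccc7)cc1)c1cc(OCc7ccccc7)c(OCc7ccccc7)c(OCc7ccccc7)c1 | intermediate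
16 | 3'-formyloxy-2H-chromene dimer (enol formate) | O=C(O[C@@H]1[C@@H](c2c(OCc7ccccc7)cc3c(c2OCc7ccccc7)C=C(OC=O)[C@@H](c2ccc(OCc7ccccc7)c(OCc7ccccc7)c2)O3)c2c(OCc7ccccc7)cc(OCc7ccccc7)cc2O[C@@H]1c1ccc(OCc7ccccc7)cc1)c1cc(OCc7ccccc7)c(OCc7ccccc7)c(OCc7ccccc7)c1 | intermediate
17 | (2'R)-flavan-3'-one dimer | O=C(O[C@@H]1[C@@H](c2c(OCc7ccccc7)cc3c(c2OCc7ccccc7)CC(=O)[C@@H](c2ccc(OCc7ccccc7)c(OCc7ccccc7)c2)O3)c2c(OCc7ccccc7)cc(OCc7ccccc7)cc2O[C@@H]1c1ccc(OCc7ccccc7)cc1)c1cc(OCc7ccccc7)c(OCc7ccccc7)c(OCc7ccccc7)c1 | intermediate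
18 | (2'R,3'R)-flavan-3'-ol dimer | O=C(O[C@@H]1[C@@H](c2c(OCc7ccccc7)cc3c(c2OCc7ccccc7)C[C@@H](O)[C@@H](c2ccc(OCc7ccccc7)c(OCc7ccccc7)c2)O3)c2c(OCc7ccccc7)cc(OCc7ccccc7)cc2O[C@@H]1c1ccc(OCc7ccccc7)cc1)c1cc(OCc7ccccc7)c(OCc7ccccc7)c(OCc7ccccc7)c1 | intermediate
19 | trideca-O-benzyl derivative of the target | O=C(O[C@@H]1[C@@H](c2c(OCc7ccccc7)cc3c(c2OCc7ccccc7)C[C@@H](OC(=O)c2cc(OCc7ccccc7)c(OCc7ccccc7)c(OCc7ccccc7)c2)[C@@H](c2ccc(OCc7ccccc7)c(OCc7ccccc7)c2)O3)c2c(OCc7ccccc7)cc(OCc7ccccc7)cc2O[C@@H]1c1ccc(OCc7ccccc7)cc1)c1cc(OCc7ccccc7)c(OCc7ccccc7)c(OCc7ccccc7)c1 | intermediate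
20 | (−)-epiafzelechin 3-O-gallate-(4β→6)-(−)-epicatechin 3-O-gallate, CNP0169607.1 | O=C(O[C@@H]1[C@@H](c2c(O)cc3c(c2O)C[C@@H](OC(=O)c2cc(O)c(O)c(O)c2)[C@@H](c2ccc(O)c(O)c2)O3)c2c(O)cc(O)cc2O[C@@H]1c1ccc(O)cc1)c1cc(O)c(O)c(O)c1 | target

**Step count**
- Total step count: 13.
- Longest linear sequence: 11 steps (1, 2, 3, 5, 6, 7, 9, 10, 11, 12, 13).

**Steps most likely to fail**

1. Step 9.
- What may go wrong: the sequence may stall after the reversible oxa-Michael addition, because the doubly ortho-substituted, electron-rich formyl group is a weak aldol acceptor and the donor-substituted iminium ion is a weak Michael acceptor. Repeated reversal of the first step could also erode facial selectivity.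
- Fallback, from 5 back to 20: ring F is then taken from the chiral pool instead of being built.
- Commercial (−)-epicatechin is benzylated on its four phenols (BnBr, K2CO3, DMF) to tetra-O-benzyl-(−)-epicatechin F1.
- F1 is brominated at the more reactive C8 (NBS, CH2Cl2, −78 °C) to 8-bromo-tetra-O-benzyl-epicatechin F2.
- F2 is esterified with 4 (DCC, DMAP) to the 8-bromo 3-O-gallate F3.
- With C8 capped, Me3SiOTf-promoted union of F3 with 5 can only take place at C6. It should give the 8'-bromo analogue of 19 F4.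
- Hydrogenolysis over Pd(OH)2/C with Et3N (1 equiv) removes bromine and all benzyl groups and gives 20.

2. Step 5.
- What may go wrong: the C4 cation may attack a carbon ortho to the silyloxy group, which would lead into the 4→8 series. It may also be captured by ring A of a second molecule.
- Fallback, from 5 back to 8: the regiochemical question is moved from the C–C bond to the oxygens.
- 5 is condensed with excess phloroglucinol, whose three ring carbons are equivalent (BF3·OEt2, THF–CH2Cl2, 0 °C). This gives the 4β-(2,4,6-trihydroxyphenyl) adduct F5.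
- The least hindered hydroxyl, para to C4, is silylated (TIPSCl 1 equiv, imidazole, DMF, 0 °C) to the mono-TIPS ether F6.
- Benzylation of the two remaining hydroxyls (BnBr, K2CO3, DMF, rt) gives 8.

3. Step 10.
- What may go wrong: the electron-rich enol formate may be epoxidised as it forms, hydrogen may migrate instead of the vinyl group, or C2' may epimerise through enolisation during formate cleavage.
- Fallback, from 15 back to 17: the formyl carbon is removed through nitrogen instead of oxygen.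
- Pinnick oxidation (NaClO2, NaH2PO4, 2-methyl-2-butene, t-BuOH–THF–H2O) gives the 2H-chromene-3'-carboxylic acid F7.
- (PhO)2P(O)N3 and Et3N in toluene give the acyl azide F8.
- At 80 °C F8 undergoes Curtius rearrangement to the vinyl isocyanate F9.
- Hydrolysis of F9 with 1 M HCl–THF at rt gives 17. This is the classical way from 2H-chromene-3-carboxylic acids to chroman-3-ones.

**Further compounds**

F1 | step 9 | tetra-O-benzyl-(−)-epicatechin | O[C@@H]1Cc2c(OCc7ccccc7)cc(OCc7ccccc7)cc2O[C@@H]1c1ccc(OCc7ccccc7)c(OCc7ccccc7)c1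
F2 | step 9 | 8-bromo-tetra-O-benzyl-epicatechin | O[C@@H]1Cc2c(OCc7ccccc7)cc(OCc7ccccc7)c(Br)c2O[C@@H]1c1ccc(OCc7ccccc7)c(OCc7ccccc7)c1
F3 | step 9 | 8-bromo-tetra-O-benzyl-epicatechin 3-O-[tris(benzyloxy)benzoate] | O=C(O[C@@H]1Cc2c(OCc7ccccc7)cc(OCc7ccccc7)c(Br)c2O[C@@H]1c1ccc(OCc7ccccc7)c(OCc7ccccc7)c1)c1cc(OCc7ccccc7)c(OCc7ccccc7)c(OCc7ccccc7)c1
F4 | step 9 | 8'-bromo analogue of 19 | O=C(O[C@@H]1[C@@H](c2c(OCc7ccccc7)c(Br)c3c(c2OCc7ccccc7)C[C@@H](OC(=O)c2cc(OCc7ccccc7)c(OCc7ccccc7)c(OCc7ccccc7)c2)[C@@H](c2ccc(OCc7ccccc7)c(OCc7ccccc7)c2)O3)c2c(OCc7ccccc7)cc(OCc7ccccc7)cc2O[C@@H]1c1ccc(OCc7ccccc7)cc1)c1cc(OCc7ccccc7)c(OCc7ccccc7)c(OCc7ccccc7)c1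
F5 | step 5 | 4β-(2,4,6-trihydroxyphenyl) adduct | O=C(O[C@@H]1[C@@H](c2c(O)cc(O)cc2O)c2c(OCc7ccccc7)cc(OCc7ccccc7)cc2O[C@@H]1c1ccc(OCc7ccccc7)cc1)c1cc(OCc7ccccc7)c(OCc7ccccc7)c(OCc7ccccc7)c1
F6 | step 5 | 4β-[2,6-dihydroxy-4-(triisopropylsilyloxy)phenyl] adduct | O=C(O[C@@H]1[C@@H](c2c(O)cc(O[Si](C(C)C)(C(C)C)C(C)C)cc2O)c2c(OCc7ccccc7)cc(OCc7ccccc7)cc2O[C@@H]1c1ccc(OCc7ccccc7)cc1)c1cc(OCc7ccccc7)c(OCc7ccccc7)c(OCc7ccccc7)c1
F7 | step 10 | (2'R)-2H-chromene-3'-carboxylic acid dimer | O=C(O[C@@H]1[C@@H](c2c(OCc7ccccc7)cc3c(c2OCc7ccccc7)C=C(C(=O)O)[C@@H](c2ccc(OCc7ccccc7)c(OCc7ccccc7)c2)O3)c2c(OCc7ccccc7)cc(OCc7ccccc7)cc2O[C@@H]1c1ccc(OCc7ccccc7)cc1)c1cc(OCc7ccccc7)c(OCc7ccccc7)c(OCc7ccccc7)c1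
F8 | step 10 | (2'R)-2H-chromene-3'-carbonyl azide dimer | O=C(O[C@@H]1[C@@H](c2c(OCc7ccccc7)cc3c(c2OCc7ccccc7)C=C(C(=O)N=[N+]=[N-])[C@@H](c2ccc(OCc7ccccc7)c(OCc7ccccc7)c2)O3)c2c(OCc7ccccc7)cc(OCc7ccccc7)cc2O[C@@H]1c1ccc(OCc7ccccc7)cc1)c1cc(OCc7ccccc7)c(OCc7ccccc7)c(OCc7ccccc7)c1
F9 | step 10 | (2'R)-3'-isocyanato-2H-chromene dimer | O=C(O[C@@H]1[C@@H](c2c(OCc7ccccc7)cc3c(c2OCc7ccccc7)C=C(N=C=O)[C@@H](c2ccc(OCc7ccccc7)c(OCc7ccccc7)c2)O3)c2c(OCc7ccccc7)cc(OCc7ccccc7)cc2O[C@@H]1c1ccc(OCc7ccccc7)cc1)c1cc(OCc7ccccc7)c(OCc7ccccc7)c(OCc7ccccc7)c1
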